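**Retrosynthetic overview**
1. The target (31) comes from the bis-silyl methyl ester macrocycle 29 by desilylation and mild ester hydrolysis.
2. Feature used: in the 14-membered ring, the acid-bearing alkene carbon (enoate α-carbon) carries a CH2CH2 link to the CH of the Z methyl-bearing trisubstituted alkene. The C(sp2)–CH2 bond is therefore cut to a (Z)-α-iodoenoate and the terminal vinyl of a (Z)-1,3-diene (seco compound 27), joined by 9-BBN hydroboration and B-alkyl Suzuki–Miyaura macrocyclisation.
3. 27 comes from arylacetaldehyde 24 by an iodo-ylide Wittig reaction; the (R)-carbinol comes from CBS reduction of ketone 20, made by enolate alkylation of methyl ketone 12 with Z-dienyl bromide 18 (Still–Gennari olefination of acrolein).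
4. 12 comes from hydroquinone by monosilylation, O-allylation/Claisen rearrangement, etherification with ethyl 2-bromoisobutyrate, ozonolysis/acetalisation and Weinreb amide/MeMgBr.
5. Ring order: the benzene ring is present from the start; the only ring formed is the 14-membered macrocycle, closed in step 15.

Key step: step 15

Remark on the chemistry: the para phenol is carried as a TIPS ether, because an aryl TBS ether would be at risk under the carbonate and phosphate bases of steps 4 and 15; metal alkoxides that are only protonated on work-up are not numbered.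

**Step 1**
Reactants: 1 hydroquinone (3 equiv)
Product: 2 4-(triisopropylsilyloxy)phenol
Conditions: TIPSCl (1 equiv), imidazole, DMF, 0 °C → rt
Reagents that add atoms: triisopropylsilyl chloride, CC(C)[Si](Cl)(C(C)C)C(C)C
Why: Statistical monosilylation of the symmetrical diphenol with hydroquinone in excess should give the mono-TIPS ether, the unreacted hydroquinone being removed by aqueous washing (phenol silylation).

**Step 2**
Reactants: 2 4-(triisopropylsilyloxy)phenol; 3 allyl bromide
Product: 4 1-(allyloxy)-4-(triisopropylsilyloxy)benzene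
Conditions: K2CO3, acetone, reflux
Reagents that add atoms: none
Why: Williamson O-allylation of the phenoxide under anhydrous carbonate, which an aryl TIPS ether tolerates.

**Step 3**
Reactants: 4 1-(allyloxy)-4-(triisopropylsilyloxy)benzene
Product: 5 2-allyl-4-(triisopropylsilyloxy)phenol
Conditions: PhNEt2, 190 °C
Reagents that add atoms: none
Why: Aromatic Claisen rearrangement ([3,3]-sigmatropic shift, then tautomerisation) should place the allyl group ortho to the freed phenol, the two ortho positions being equivalent.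

**Step 4**
Reactants: 5 2-allyl-4-(triisopropylsilyloxy)phenol; 6 ethyl 2-bromo-2-methylpropanoate (excess)
Product: 7 ethyl 2-[2-allyl-4-(triisopropylsilyloxy)phenoxy]-2-methylpropanoate
Conditions: Cs2CO3, MeCN, 70 °C
Reagents that add atoms: none
Why: SN2 O-alkylation of the caesium phenoxide by the carbonyl-activated tertiary α-bromo ester is the standard route to aryloxyisobutyrates, the bromo ester being used in excess to offset its elimination.

**Step 5**
Reactants: 7 ethyl 2-[2-allyl-4-(triisopropylsilyloxy)phenoxy]-2-methylpropanoate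
Product: 10 ethyl 2-[2-(2,2-dimethoxyethyl)-4-(triisopropylsilyloxy)phenoxy]-2-methylpropanoate, via ozonide 8 (not isolated), via aldehyde 9 (not isolated)
Conditions: O3, CH2Cl2, −78 °C; Me2S, → rt; then HC(OMe)3, MeOH, TsOH (cat.), rt
Reagents that add atoms: ozone, [O-][O+]=O (oxygen atoms of 8 and 9 only); trimethyl orthoformate, COC(OC)OC (both methoxy groups of 10)
Why: Ozonolysis of the only alkene with reductive work-up should give the arylacetaldehyde, which is converted at once to its dimethyl acetal (acid-catalysed acetalisation) so that the enolisable aldehyde is never handled.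

**Step 6**
Reactants: 10 ethyl 2-[2-(2,2-dimethoxyethyl)-4-(triisopropylsilyloxy)phenoxy]-2-methylpropanoate
Product: 12 3-[2-(2,2-dimethoxyethyl)-4-(triisopropylsilyloxy)phenoxy]-3-methylbutan-2-one, via Weinreb amide 11 (not isolated)
Conditions: MeNH(OMe)·HCl, i-PrMgCl, THF, −20 → 0 °C; then MeMgBr, 0 °C → rt; aq. NH4Cl
Reagents that add atoms: N,O-dimethylhydroxylamine hydrochloride, CNOC.Cl (the N(OMe)Me group of 11 only); methylmagnesium bromide, C[Mg]Br (the methyl group of 12)
Why: Magnesium-amide aminolysis of the ester gives the Weinreb amide, and Grignard addition stops at the chelated tetrahedral adduct, so work-up should release the methyl ketone without over-addition (Weinreb ketone synthesis).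

**Step 7**
Reactants: 13 acrolein; 14 ethyl 2-[bis(2,2,2-trifluoroethoxy)phosphoryl]propanoate
Product: 16 ethyl (2Z)-2-methylpenta-2,4-dienoate, via potassium phosphonate carbanion 15 (not isolated)
Conditions: KHMDS, 18-crown-6, THF, −78 °C; then acrolein, −78 °C
Reagents that add atoms: potassium hexamethyldisilazide, C[Si](C)(C)[N-][Si](C)(C)C.[K+] (potassium of 15 only)
Why: Still–Gennari olefination, in which the electron-poor phosphonate under dissociating conditions eliminates kinetically to the Z-enoate, so the ester carbon ends up cis to the vinyl group.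

**Step 8**
Reactants: 16 ethyl (2Z)-2-methylpenta-2,4-dienoate
Product: 17 (2Z)-2-methylpenta-2,4-dien-1-ol
Conditions: DIBAL-H, CH2Cl2, −78 °C; Rochelle salt
Reagents that add atoms: none
Why: DIBAL-H 1,2-reduction of the conjugated ester to the allylic alcohol does not touch the alkene geometry.

**Step 9**
Reactants: 17 (2Z)-2-methylpenta-2,4-dien-1-ol
Product: 18 (2Z)-1-bromo-2-methylpenta-2,4-diene
Conditions: CBr4, PPh3, CH2Cl2, −20 → 0 °C; used directly as a solution
Reagents that add atoms: carbon tetrabromide, BrC(Br)(Br)Br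
Why: Appel bromination converts the primary allylic alcohol to the bromide by SN2 under neutral conditions, which should avoid ionisation and loss of the Z geometry.

**Step 10**
Reactants: 12 3-[2-(2,2-dimethoxyethyl)-4-(triisopropylsilyloxy)phenoxy]-3-methylbutan-2-one; 18 (2Z)-1-bromo-2-methylpenta-2,4-diene
Product: 20 (6Z)-2-[2-(2,2-dimethoxyethyl)-4-(triisopropylsilyloxy)phenoxy]-2,6-dimethylnona-6,8-dien-3-one, via lithium enolate 19 (not isolated)
Conditions: LDA, THF, −78 °C; then 18, DMPU, −78 → −30 °C
Reagents that add atoms: lithium diisopropylamide, [Li+].CC(C)[N-]C(C)C (lithium of 19 only)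
Why: The ketone can enolise only towards its methyl group (the other α-carbon is quaternary), and SN2 C-alkylation of this lithium enolate by the primary pentadienyl bromide should extend the chain with the Z alkene intact (enolate alkylation).

**Step 11**
Reactants: 20 (6Z)-2-[2-(2,2-dimethoxyethyl)-4-(triisopropylsilyloxy)phenoxy]-2,6-dimethylnona-6,8-dien-3-one
Product: 21 (3R,6Z)-2-[2-(2,2-dimethoxyethyl)-4-(triisopropylsilyloxy)phenoxy]-2,6-dimethylnona-6,8-dien-3-ol
Conditions: (S)-Me-CBS (0.3 equiv), catecholborane, toluene, −78 → −40 °C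
Reagents that add atoms: none
Why: Corey–Bakshi–Shibata reduction, in which the (S)-oxazaborolidine binds the ketone with the bulky aryloxy-bearing quaternary carbon as the large group and delivers hydride to the face that gives the (R)-carbinol, while catecholborane at low temperature does not hydroborate the diene.

**Step 12**
Reactants: 21 (3R,6Z)-2-[2-(2,2-dimethoxyethyl)-4-(triisopropylsilyloxy)phenoxy]-2,6-dimethylnona-6,8-dien-3-ol
Product: 22 (3R,6Z)-3-(tert-butyldimethylsilyloxy) ether of 21 (TBS on the secondary alcohol; acetal and aryl TIPS ether unchanged)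
Conditions: TBSOTf, 2,6-lutidine, CH2Cl2, −78 °C
Reagents that add atoms: tert-butyldimethylsilyl triflate, CC(C)(C)[Si](C)(C)OS(=O)(=O)C(F)(F)F
Why: Silyl triflate silylation is needed for this hindered neopentyl-type secondary alcohol and, buffered by lutidine at −78 °C, should be faster than any activation of the dimethyl acetal.

**Step 13**
Reactants: 22 TBS ether dimethyl acetal
Product: 24 2-{2-[((3R,6Z)-3-(tert-butyldimethylsilyloxy)-2,6-dimethylnona-6,8-dien-2-yl)oxy]-5-(triisopropylsilyloxy)phenyl}acetaldehyde, via collidinium salt 23 (not isolated)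
Conditions: TESOTf, 2,4,6-collidine, CH2Cl2, 0 °C; then H2O, rt; crude aldehyde used at once
Reagents that add atoms: triethylsilyl triflate, CC[Si](CC)(CC)OS(=O)(=O)C(F)(F)F (triflate counter-ion of 23 only); 2,4,6-collidine, Cc1cc(C)nc(C)c1 (pyridinium part of 23 only); water, O (carbonyl oxygen of 24)
Why: Silyl triflate/collidine acetal cleavage turns the dimethyl acetal into a collidinium salt that water hydrolyses to the aldehyde under nearly neutral conditions, which should spare both silyl ethers, the Z-diene and the tertiary aryl ether.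

**Step 14**
Reactants: 24 arylacetaldehyde; 25 methyl (triphenylphosphoranylidene)acetate
Product: 27 methyl (2Z)-4-{2-[((3R,6Z)-3-(tert-butyldimethylsilyloxy)-2,6-dimethylnona-6,8-dien-2-yl)oxy]-5-(triisopropylsilyloxy)phenyl}-2-iodobut-2-enoate (seco compound), via iodo-ylide 26 (not isolated)
Conditions: 25, NIS, CH2Cl2, −20 °C; then K2CO3, 24, −20 °C → rt
Reagents that add atoms: N-iodosuccinimide, O=C1CCC(=O)N1I
Why: Wittig olefination with the stabilised α-iodo ylide, made in the flask by iodination of the ester ylide, should place the ester trans to the arylmethyl group and so give the (Z)-α-iodoenoate under conditions too mild to move the skipped double bond.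

**Step 15**
Reactants: 27 seco Z-diene (Z)-α-iodoenoate
Product: 29 bis-silyl methyl ester of the target (14-membered ring; ester trans to the arylmethyl CH2 so that the two ring CH2 groups on the enoate are cis; Z methyl-bearing alkene; (R)-OTBS; aryl OTIPS), via B-alkyl-9-BBN borane 28 (not isolated)
Conditions: 9-BBN, THF, 0 °C → rt; then slow addition (syringe pump) to Pd(dppf)Cl2 (20 mol%), AsPh3 (20 mol%), aq. K3PO4, THF/DMF, rt, about 1 mM
Reagents that add atoms: 9-borabicyclo[3.3.1]nonane, B1C2CCCC1CCC2 (boron and bicyclic carbons of 28 only; 29 keeps only its hydrogen)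
Why: 9-BBN adds anti-Markovnikov to the only monosubstituted alkene, the terminal vinyl of the Z-diene; Pd(0) then inserts into the C–I bond with retention, the phosphate-activated borate transfers its primary alkyl group to palladium, and C(sp2)–C(sp3) reductive elimination joins the enoate α-carbon to its CH2 substituent. The closest known reaction type is the macrocyclising B-alkyl Suzuki–Miyaura coupling of 9-BBN alkylboranes with alkenyl iodides, α-iodoenoates included. The 14-membered ring is closed end to end through a large palladacycle, with both ring alkenes already in their cis-in-ring geometry and the ortho-disubstituted arene turning the chain ends towards each other. No stereocentre is formed, and the remote (R)-silyloxy centre is not touched. The step needs chemoselective hydroboration (secured by the steric demand of 9-BBN, which should leave the trisubstituted alkenes and the enoate alone), retention of the iodoalkene geometry (stereoretentive oxidative addition and reductive elimination) and ring closure over oligomerisation (slow addition at high dilution). Aqueous phosphate at room temperature should be mild enough to leave the γ-acidic benzylic CH2 of the skipped enoate and the aryl TIPS ether intact.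

**Step 16**
Reactants: 29 bis-silyl methyl ester macrocycle
Product: 30 methyl ester of the target
Conditions: TBAF, AcOH (1:1), THF, 0 → 40 °C
Reagents that add atoms: none
Why: Fluoride cleaves both the aryl TIPS and the alkyl TBS ether, and the acetic acid buffer should keep the medium from becoming basic enough to isomerise the skipped enoate (fluoride desilylation).

**Step 17**
Reactants: 30 methyl ester of the target
Product: 31 target
Conditions: Me3SnOH, 1,2-dichloroethane, 70 °C; then 5% aq. HCl
Reagents that add atoms: trimethyltin hydroxide, C[Sn](C)(C)O (one carboxyl oxygen)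
Why: Trimethyltin hydroxide hydrolysis cleaves the methyl ester by tin-assisted hydroxide delivery under nearly neutral conditions, which should avoid the double-bond migration that ordinary saponification could cause.

**Compound list**
1 | hydroquinone | Oc1ccc(O)cc1 | starting material
2 | 4-(triisopropylsilyloxy)phenol | CC(C)[Si](Oc1ccc(O)cc1)(C(C)C)C(C)C | intermediate
3 | allyl bromide | C=CCBr | starting material
4 | 1-(allyloxy)-4-(triisopropylsilyloxy)benzene | C=CCOc1ccc(O[Si](C(C)C)(C(C)C)C(C)C)cc1 | intermediate
5 | 2-allyl-4-(triisopropylsilyloxy)phenol | C=CCc1cc(O[Si](C(C)C)(C(C)C)C(C)C)ccc1O | intermediate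
6 | ethyl 2-bromo-2-methylpropanoate | CCOC(=O)C(C)(C)Br | starting material
7 | ethyl 2-[2-allyl-4-(triisopropylsilyloxy)phenoxy]-2-methylpropanoate | CCOC(=O)C(C)(C)Oc1ccc(O[Si](C(C)C)(C(C)C)C(C)C)cc1CC=C | intermediate
8 | ozonide of 7 (3-arylmethyl-1,2,4-trioxolane; not isolated) | CCOC(=O)C(C)(C)Oc1ccc(O[Si](C(C)C)(C(C)C)C(C)C)cc1CC1OCOO1 | intermediate
9 | ethyl 2-methyl-2-[2-(2-oxoethyl)-4-(triisopropylsilyloxy)phenoxy]propanoate (not isolated) | CCOC(=O)C(C)(C)Oc1ccc(O[Si](C(C)C)(C(C)C)C(C)C)cc1CC=O | intermediate
10 | ethyl 2-[2-(2,2-dimethoxyethyl)-4-(triisopropylsilyloxy)phenoxy]-2-methylpropanoate | CCOC(=O)C(C)(C)Oc1ccc(O[Si](C(C)C)(C(C)C)C(C)C)cc1CC(OC)OC | intermediate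
11 | 2-[2-(2,2-dimethoxyethyl)-4-(triisopropylsilyloxy)phenoxy]-N-methoxy-N,2-dimethylpropanamide (Weinreb amide; not isolated) | CON(C)C(=O)C(C)(C)Oc1ccc(O[Si](C(C)C)(C(C)C)C(C)C)cc1CC(OC)OC | intermediate
12 | 3-[2-(2,2-dimethoxyethyl)-4-(triisopropylsilyloxy)phenoxy]-3-methylbutan-2-one | CC(=O)C(C)(C)Oc1ccc(O[Si](C(C)C)(C(C)C)C(C)C)cc1CC(OC)OC | intermediate
13 | acrolein | C=CC=O | starting material
14 | ethyl 2-[bis(2,2,2-trifluoroethoxy)phosphoryl]propanoate | CCOC(=O)C(C)P(=O)(OCC(F)(F)F)OCC(F)(F)F | starting material
15 | potassium salt of the α-carbanion of 14 (not isolated) | CCOC(=O)[C-](C)P(=O)(OCC(F)(F)F)OCC(F)(F)F.[K+] | intermediate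
16 | ethyl (2Z)-2-methylpenta-2,4-dienoate | C=C/C=C(C)\C(=O)OCC | intermediate
17 | (2Z)-2-methylpenta-2,4-dien-1-ol | C=C/C=C(C)\CO | intermediate
18 | (2Z)-1-bromo-2-methylpenta-2,4-diene | C=C/C=C(C)\CBr | intermediate
19 | lithium enolate of 12, enolised towards the methyl group (not isolated) | [Li+].C=C([O-])C(C)(C)Oc1ccc(O[Si](C(C)C)(C(C)C)C(C)C)cc1CC(OC)OC | intermediate
20 | (6Z)-2-[2-(2,2-dimethoxyethyl)-4-(triisopropylsilyloxy)phenoxy]-2,6-dimethylnona-6,8-dien-3-one | C=C/C=C(C)\CCC(=O)C(C)(C)Oc1ccc(O[Si](C(C)C)(C(C)C)C(C)C)cc1CC(OC)OC | intermediate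
21 | (3R,6Z)-2-[2-(2,2-dimethoxyethyl)-4-(triisopropylsilyloxy)phenoxy]-2,6-dimethylnona-6,8-dien-3-ol | C=C/C=C(C)\CC[C@@H](O)C(C)(C)Oc1ccc(O[Si](C(C)C)(C(C)C)C(C)C)cc1CC(OC)OC | intermediate
22 | (3R,6Z) TBS ether of 21 (dimethyl acetal, aryl TIPS ether) | C=C/C=C(C)\CC[C@@H](O[Si](C)(C)C(C)(C)C)C(C)(C)Oc1ccc(O[Si](C(C)C)(C(C)C)C(C)C)cc1CC(OC)OC | intermediate
23 | N-(1-methoxy-2-arylethyl)-2,4,6-trimethylpyridinium triflate from 22 (mixture at the N,O-acetal carbon; not isolated) | C=C/C=C(C)\CC[C@@H](O[Si](C)(C)C(C)(C)C)C(C)(C)Oc1ccc(O[Si](C(C)C)(C(C)C)C(C)C)cc1CC(OC)[n+]1c(C)cc(C)cc1C.[O-]S(=O)(=O)C(F)(F)F | intermediate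
24 | 2-{2-[((3R,6Z)-3-(tert-butyldimethylsilyloxy)-2,6-dimethylnona-6,8-dien-2-yl)oxy]-5-(triisopropylsilyloxy)phenyl}acetaldehyde | C=C/C=C(C)\CC[C@@H](O[Si](C)(C)C(C)(C)C)C(C)(C)Oc1ccc(O[Si](C(C)C)(C(C)C)C(C)C)cc1CC=O | intermediate
25 | methyl (triphenylphosphoranylidene)acetate | COC(=O)C=P(c1ccccc1)(c1ccccc1)c1ccccc1 | starting material
26 | methyl iodo(triphenylphosphoranylidene)acetate (not isolated) | COC(=O)C(I)=P(c1ccccc1)(c1ccccc1)c1ccccc1 | intermediate
27 | methyl (2Z)-4-{2-[((3R,6Z)-3-(tert-butyldimethylsilyloxy)-2,6-dimethylnona-6,8-dien-2-yl)oxy]-5-(triisopropylsilyloxy)phenyl}-2-iodobut-2-enoate (seco compound) | C=C/C=C(C)\CC[C@@H](O[Si](C)(C)C(C)(C)C)C(C)(C)Oc1ccc(O[Si](C(C)C)(C(C)C)C(C)C)cc1C/C=C(I)/C(=O)OC | intermediate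
28 | B-alkyl-9-BBN adduct of 27, boron on the former terminal vinyl carbon (not isolated) | B1(C2CCCC1CCC2)CC/C=C(C)\CC[C@@H](O[Si](C)(C)C(C)(C)C)C(C)(C)Oc1ccc(O[Si](C(C)C)(C(C)C)C(C)C)cc1C/C=C(I)/C(=O)OC | intermediate
29 | bis-silyl methyl ester of the target (14-membered macrocycle; alkyl OTBS, aryl OTIPS) | C/C1=C/CC/C(C(=O)OC)=C\Cc2cc(O[Si](C(C)C)(C(C)C)C(C)C)ccc2OC(C)(C)[C@H](O[Si](C)(C)C(C)(C)C)CC1 | intermediate
30 | methyl ester of the target | C/C1=C/CC/C(C(=O)OC)=C\Cc2cc(O)ccc2OC(C)(C)[C@H](O)CC1 | intermediate
31 | target | C/C1=C/CC/C(C(=O)O)=C\Cc2cc(O)ccc2OC(C)(C)[C@H](O)CC1 | target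

**Totals**
Total step count: 17 (14 in the main line, 3 in the side branch to bromide 18).
Longest linear sequence: 14 steps (steps 1–6 and 10–17, from hydroquinone).

**Steps most likely to fail**

Step 15 (macrocyclisation). Intermolecular coupling to oligomers, protodeboronation or β-hydride loss may outrun the slow ring-closing transmetalation, and the base may move the skipped double bond. The fallback closes the same ring at the enoate C=C by an intramolecular Horner–Wadsworth–Emmons reaction. It sets out from 22: hydroboration with 9-BBN would give the B-alkyl-9-BBN adduct F1, and perborate oxidation the primary homoallylic alcohol F2. I2/PPh3/imidazole would give the primary iodide F3, and alkylation of the sodium salt of trimethyl phosphonoacetate (in excess) the phosphonoacetate acetal F4. Mild aqueous acid (PPTS, wet acetone), tolerable now that the diene is gone, would give the phosphonoacetate aldehyde F5. LiCl/DBU in MeCN at high dilution should then close the ring with the ester trans to the arylmethyl group, returning to the route at 29.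

Step 10 (enolate alkylation). Proton transfer between the product ketone and unreacted enolate may lead to double alkylation, and the pentadienyl bromide may be attacked at its remote terminus or ionise. The fallback uses an aza-enolate and sets out from 12: condensation with 1,1-dimethylhydrazine would give the N,N-dimethylhydrazone F6. Deprotonation with LDA would give the lithiated hydrazone F7, which should be monoalkylated cleanly by 18 at −78 °C to the alkylated hydrazone F8. Hydrolysis with aqueous Cu(OAc)2 at neutral pH, which the acetal and diene tolerate, comes back to the route at 20.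

Step 14 (iodo-olefination). Geometric control in the Wittig reaction may be poor, and the enolisable arylacetaldehyde may self-condense before the sluggish halo-ylide reacts. The fallback replaces the ylide chemistry by a chromium(II)-mediated olefination and sets out from 24: CrCl2 and methyl tribromoacetate in THF at rt (Reformatsky-type addition, then elimination) should give the (Z)-α-bromoenoate F9 with high Z selectivity under neutral conditions. Its hydroboration to the B-alkyl-9-BBN adduct F10 and the same palladium-catalysed ring closure, now on the activated alkenyl bromide, come back to the route at 29.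

**Further compounds**
F1 | step 15 | B-alkyl-9-BBN adduct of 22 (not isolated) | B1(C2CCCC1CCC2)CC/C=C(C)\CC[C@@H](O[Si](C)(C)C(C)(C)C)C(C)(C)Oc1ccc(O[Si](C(C)C)(C(C)C)C(C)C)cc1CC(OC)OC
F2 | step 15 | (3Z,7R)-7-(tert-butyldimethylsilyloxy)-8-[2-(2,2-dimethoxyethyl)-4-(triisopropylsilyloxy)phenoxy]-4,8-dimethylnon-3-en-1-ol | OCC/C=C(C)\CC[C@@H](O[Si](C)(C)C(C)(C)C)C(C)(C)Oc1ccc(O[Si](C(C)C)(C(C)C)C(C)C)cc1CC(OC)OC
F3 | step 15 | primary iodide from F2 | ICC/C=C(C)\CC[C@@H](O[Si](C)(C)C(C)(C)C)C(C)(C)Oc1ccc(O[Si](C(C)C)(C(C)C)C(C)C)cc1CC(OC)OC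
F4 | step 15 | methyl 2-(dimethoxyphosphoryl)alkanoate from F3 (acetal intact; mixture at the phosphonate α-carbon) | COC(=O)C(CC/C=C(C)\CC[C@@H](O[Si](C)(C)C(C)(C)C)C(C)(C)Oc1ccc(O[Si](C(C)C)(C(C)C)C(C)C)cc1CC(OC)OC)P(=O)(OC)OC
F5 | step 15 | phosphonoacetate arylacetaldehyde from F4 | COC(=O)C(CC/C=C(C)\CC[C@@H](O[Si](C)(C)C(C)(C)C)C(C)(C)Oc1ccc(O[Si](C(C)C)(C(C)C)C(C)C)cc1CC=O)P(=O)(OC)OC
F6 | step 10 | N,N-dimethylhydrazone of 12 | CN(C)N=C(C)C(C)(C)Oc1ccc(O[Si](C(C)C)(C(C)C)C(C)C)cc1CC(OC)OC
F7 | step 10 | lithiated hydrazone (aza-enolate) of F6 (not isolated) | [Li+].C=C([N-]N(C)C)C(C)(C)Oc1ccc(O[Si](C(C)C)(C(C)C)C(C)C)cc1CC(OC)OC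
F8 | step 10 | N,N-dimethylhydrazone of 20 | C=C/C=C(C)\CCC(=NN(C)C)C(C)(C)Oc1ccc(O[Si](C(C)C)(C(C)C)C(C)C)cc1CC(OC)OC
F9 | step 14 | (Z)-α-bromoenoate analogue of 27 | C=C/C=C(C)\CC[C@@H](O[Si](C)(C)C(C)(C)C)C(C)(C)Oc1ccc(O[Si](C(C)C)(C(C)C)C(C)C)cc1C/C=C(Br)/C(=O)OC
F10 | step 14 | B-alkyl-9-BBN adduct of F9 (not isolated) | B1(C2CCCC1CCC2)CC/C=C(C)\CC[C@@H](O[Si](C)(C)C(C)(C)C)C(C)(C)Oc1ccc(O[Si](C(C)C)(C(C)C)C(C)C)cc1C/C=C(Br)/C(=O)OC
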